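(The data stem from a simulated flask with made-up constants; noise was put on by code.)

The meeting had 3 questions before it, all on one flask of substrate under a held gas phase.

in all of them: gas phase 8.8 mM (held); added ligand 170 mM
- teal: substrate 0.28 M; free catalyst 30 mM; run made earlier
- grey: substrate 0.44 M; free catalyst 30 mM; run made earlier
- violet: substrate 0.20 M; free catalyst 45 mM; run made earlier
- flask: substrate 0.20 M; free catalyst 30 mM; time 30 h

| run | time / h | target / % |
|---|---|---|
| teal | 3.00 | 0.2 |
| teal | 10.0 | 5.1 |
| teal | 15.0 | 6.0 |
| teal | 25.0 | 9.0 |
| teal | 40.0 | 11.1 |
| grey | 8.00 | 4.6 |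
| grey | 15.0 | 5.7 |
| grey | 20.0 | 6.3 |
| grey | 30.0 | 8.9 |
| grey | 40.0 | 11.1 |
| violet | 3.00 | 2.1 |
| violet | 10.0 | 7.5 |
| violet | 15.0 | 8.7 |
| violet | 25.0 | 13.5 |
| violet | 40.0 | 16.7 |

(scatter of a reading: 1 percentage point)

- at the start none of the gas is dissolved
- what may be going on: gas phase <-> dissolved gas; substrate + dissolved gas + free catalyst -> free catalyst + target; dissolved gas -> decomposed reagent; free catalyst + added ligand <-> idle complex; free catalyst -> spent catalyst

- how much target there is at 30 h, in percent of the substrate charged
- the change that raises the amount of target at 30 h, in percent of the substrate charged most ("none" if none brings more than 2 percentage points) (Saturday's / Sunday's / Tuesday's / none)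
- amount of target at 30 h, in percent of the substrate charged, after Tuesday's

- Saturday's: doubling the transfer coefficient of the gas phase, all else as stated
- Sunday's: doubling the amount of free catalyst, all else as stated
- Tuesday's: doubling the saturation concentration of gas phase, all else as stated

The chair opened with the readings at 40.0 h: teal and grey both stood at 11.1%, although teal was charged with 0.28 M substrate and grey with 0.44 M. She concluded that, with a scatter of 1 percentage point on each reading, these two readings do not tell the charges apart, and that with 11.1% of it read as target the substrate stays near its charge, so it could be frozen there.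

I proposed freezing one thing more, the late gain, which is the fraction of the substrate charged that becomes target per hour after the early readings: from 10.0 h to 40.0 h, teal gives 0.00200 h⁻¹. Grey, at the same catalyst, gives 0.00203 h⁻¹. Violet gives 0.00307 h⁻¹, and its catalyst charge is 1.50 times teal's, so the gain follows the catalyst. My reckoning for the flask was teal's reading at 10.0 h plus this gain up to 30 h, which makes 9.10%, with each reading carrying a scatter of 1 point.

The forecast then stated 9.5%, chose Tuesday's and gave 18.1% after it, while warning that “Sunday's nearly ties but drains slightly more gas”. I pointed out that every earlier run held the gas at 8.8 mM, so the gain cannot test that choice.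

The flask gives 10.6%, which is 1.5 points above my reckoning. Tuesday's wins with 9.6 points, against 6 points for Sunday's and 2.6 points for Saturday's, and it reaches 20.2%.

    gas phase ⇌ dissolved gas, rate k1*(csat - [dissolved gas]) (kL = 1.08 × 10⁻⁴ s⁻¹)
    substrate + dissolved gas + free catalyst → free catalyst + target (k = 0.0240 L² mol⁻² s⁻¹)
    dissolved gas → decomposed reagent (k = 4.38 × 10⁻⁶ s⁻¹)
    free catalyst + added ligand ⇌ idle complex (K = 2.30 L mol⁻¹, k = 1.27 × 10⁻⁴ L mol⁻¹ s⁻¹)
    free catalyst → spent catalyst (k = 2.82 × 10⁻⁵ s⁻¹)

Left until 12 h, the same flask takes the same reckoning: teal's reading at 10.0 h plus the gain gives 5.50%, and the flask holds 6.15%.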